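## Retrosynthetic overview
1. The C12–O bond is made last. Punaglandin 4 comes from a planar 9‑silyloxyfulvene and ¹O₂ (sensitised photooxygenation). The C6‑OAc centre selects the face through A(1,3) strain, so C12 is relayed from C6 and the ring partner can be racemic.
2. C7=C8 comes from an aldol condensation of rac‑2‑chloro‑4‑[(Z)‑oct‑2‑enyl]cyclopent‑2‑enone with a C1–C7 aldehyde.
3. C3–C4 comes from a visible‑light Giese addition of the mono‑iodide of L‑threitol acetonide (L‑tartaric acid pool; C5 and C6 are bought) to methyl acrylate.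
4. C12–C13 comes from α′‑alkylation of 2‑chloro‑3‑ethoxycyclopentenone with (Z)‑1‑bromooct‑2‑ene, followed by reductive carbonyl transposition.
5. Rings: the only carbocycle is bought (3‑ethoxycyclopentenone) and never opened, so there is no ring‑forming step. The dioxolane is a bought temporary ring, removed in step 10.

Assumptions: compounds 1, 3, 7 and 9 are taken as commercial. Prostanoid numbering (C1 = ester carbon … C20) is used for advanced intermediates.

## Route

**Step 1**
Reactants: 1, (Z)‑oct‑2‑en‑1‑ol
Product: 2, (Z)‑1‑bromooct‑2‑ene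
Conditions: CBr4, PPh3, CH2Cl2, 0 °C
Reagents that add atoms: carbon tetrabromide, BrC(Br)(Br)Br
Why: Appel bromination is a neutral SN2 at the primary allylic carbon, so the Z‑alkene is kept and no stereocentre is involved.

**Step 2**
Reactants: 3, 3‑ethoxycyclopent‑2‑en‑1‑one
Product: 4, 2‑chloro‑3‑ethoxycyclopent‑2‑en‑1‑one
Conditions: NCS, CH2Cl2, 0 °C → rt
Reagents that add atoms: N‑chlorosuccinimide, O=C1CCC(=O)N1Cl
Why: Electrophilic α‑halogenation of a vinylogous ester, in which the push–pull enol ether attacks Cl⁺ at C2 only and then loses H⁺.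

**Step 3**
Reactants: 4, 2‑chloro‑3‑ethoxycyclopent‑2‑en‑1‑one; 2, (Z)‑1‑bromooct‑2‑ene
Product: 5, rac‑2‑chloro‑3‑ethoxy‑5‑[(Z)‑oct‑2‑en‑1‑yl]cyclopent‑2‑en‑1‑one
Conditions: LDA, THF, −78 °C; then 2, DMPU, −78 → −30 °C
Reagents that add atoms: none (both partners are numbered reactants)
Why: Stork–Danheiser kinetic α′‑enolate alkylation, where the primary allylic bromide reacts by SN2 with the Z geometry kept, and the new centre (future C12) is racemic and is erased in step 11.

**Step 4**
Reactants: 5
Product: 6, rac‑2‑chloro‑4‑[(Z)‑oct‑2‑en‑1‑yl]cyclopent‑2‑en‑1‑one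
Conditions: DIBAL‑H, CH2Cl2, −78 °C; then 1 M HCl, THF, 0 °C → rt
Reagents that add atoms: water, O (supplies the new C=O oxygen)
Why: Stork–Danheiser 1,2‑reduction followed by acidic enol‑ether hydrolysis transposes the carbonyl, which puts Cl at the α position and the octenyl chain at the γ position.

**Step 5**
Reactants: 7, (4S,5S)‑2,2‑dimethyl‑1,3‑dioxolane‑4,5‑dimethanol (2,3‑O‑isopropylidene‑L‑threitol)
Product: 8, [(4S,5R)‑5‑(iodomethyl)‑2,2‑dimethyl‑1,3‑dioxolan‑4‑yl]methanol
Conditions: I2 (1.0 equiv), PPh3, imidazole, THF, 0 °C (diol recovered and recycled)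
Reagents that add atoms: iodine, II
Why: Appel‑type mono‑iodination of a C2‑symmetric diol, where the two OH groups are homotopic (only a statistical issue) and the two bought stereocentres are untouched.

**Step 6**
Reactants: 8; 9, methyl acrylate
Product: 10, methyl 4‑[(4S,5S)‑5‑(hydroxymethyl)‑2,2‑dimethyl‑1,3‑dioxolan‑4‑yl]butanoate
Conditions: 4CzIPN (2 mol %), Et3N, H2O, MeCN, 450 nm LEDs, rt
Reagents that add atoms: methyl acrylate (9), C=CC(=O)OC
Why: Photochemical Giese reaction in which a photogenerated α‑aminoalkyl radical abstracts iodine and the primary C4 radical adds to acrylate to form C3–C4, leaving the adjacent stereocentres, the free OH and the acetonide unaffected.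

**Step 7**
Reactants: 10
Product: 11, methyl 4‑[(4S,5R)‑5‑formyl‑2,2‑dimethyl‑1,3‑dioxolan‑4‑yl]butanoate
Conditions: Dess–Martin periodinane, NaHCO3, CH2Cl2, 0 °C → rt
Reagents that add atoms: none
Why: Dess–Martin oxidation is mild and buffered, and the trans‑dioxolane aldehyde is the thermodynamic epimer, so C6 is not eroded.

**Step 8**
Reactants: 6 (1.2 equiv); 11
Product: 12, methyl 4‑[(4S,5S)‑5‑{[3‑chloro‑2‑oxo‑5‑((Z)‑oct‑2‑enyl)cyclopent‑3‑en‑1‑yl](hydroxy)methyl}‑2,2‑dimethyl‑1,3‑dioxolan‑4‑yl]butanoate (mixture at C7, C8 and C12)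
Conditions: LDA, THF, −78 °C; then 11, −78 °C; AcOH quench
Reagents that add atoms: none
Why: Aldol addition of the kinetic cross‑conjugated lithium enolate (C8) to the aldehyde, which reacts far faster than the methyl ester at −78 °C, and the C7, C8 and C12 centres are all destroyed later, so the diastereomer mixture is carried on.

**Step 9**
Reactants: 12
Product: 13, methyl 4‑[(4S,5S)‑5‑{(E)‑[3‑chloro‑2‑oxo‑5‑((Z)‑oct‑2‑enyl)cyclopent‑3‑en‑1‑ylidene]methyl}‑2,2‑dimethyl‑1,3‑dioxolan‑4‑yl]butanoate (7E; about 1:1 at C12)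
Conditions: MsCl, DMAP, CH2Cl2, 0 °C → rt
Reagents that add atoms: none
Why: Mesylation followed by E1cB elimination gives the thermodynamic E‑alkylidene (C6 anti to C9=O), as is usual for 5‑alkylidenecyclopent‑2‑enones.

**Step 10**
Reactants: 13
Product: 14, methyl (5S,6S,7E,14Z)‑5,6‑diacetoxy‑10‑chloro‑9‑oxoprosta‑7,10,14‑trien‑1‑oate (12‑deoxy compound; about 1:1 at C12)
Conditions: TFA–H2O (9:1), CH2Cl2, 0 °C; concentrate; then Ac2O, pyridine, cat. DMAP, 0 °C → rt, Ar (one flask, two stages)
Reagents that add atoms: acetic anhydride, CC(=O)OC(C)=O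
Why: Acetal hydrolysis and then O‑acetylation break no C5–O or C6–O bond (retention), and immediate acetylation prevents δ‑lactonisation of the C5‑OH onto C1.

**Step 11**
Reactants: 14
Product: 15, methyl (5S,6S,7E,14Z)‑5,6‑diacetoxy‑10‑chloro‑9‑(triethylsilyloxy)prosta‑7,9,11,14‑tetraen‑1‑oate (9‑silyloxyfulvene; single compound)
Conditions: TESOTf, Et3N, CH2Cl2, −78 → −30 °C; cold pentane/NaHCO3 work‑up, short Florisil plug, used at once
Reagents that add atoms: triethylsilyl triflate, CC[Si](CC)(CC)OS(=O)(=O)C(F)(F)F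
Why: Vinylogous soft enolisation (silyl dienol ether formation) works here because C8 has no α′‑H and C6–H is held in the π‑nodal plane by A(1,3) strain, so only the ring C12–H is aligned and removed, and both C12 epimers converge on one planar fulvene.

**Step 12**
Reactants: 15
Product: 16, punaglandin 4, methyl (5S,6S,7E,12R,14Z)‑5,6‑diacetoxy‑10‑chloro‑12‑hydroxy‑9‑oxoprosta‑7,10,14‑trien‑1‑oate
Conditions: O2, tetraphenylporphyrin (1 mol %), CH2Cl2, −78 °C, 590 nm LEDs; PPh3, −78 → 0 °C; HF·pyridine, MeCN, 0 °C
Reagents that add atoms: dioxygen, O=O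
Why: Proposed new method: sensitised ¹O₂ adds [4+2] across C9/C12 of the electron‑rich cyclopentadiene core of 15, which is its only s‑cis diene and should react far faster than the ene pathway at the isolated Z‑alkene; the bicyclic endoperoxide is a peroxy silyl ketal at C9, so it collapses heterolytically (O→O silyl shift) to C9=O and C12–OOSiEt3, which PPh3 and HF convert to C12–OH without breaking the C12–O bond; C12 is set by C6 because A(1,3) strain between C13H2 and C6 locks C6–H in the fulvene plane, the C6 acetoxy group (its C=O eclipsing C6–H) shields one face and repels ¹O₂ electrostatically, and the extended C5–C4 chain leaves only C5–H over the other face, so O2 enters anti to OAc, which for the 6S,7E substrate gives 12R (my estimate is dr about 5:1, with the epimer separable); the closest known reaction types are photooxygenation of fulvenes and of 2‑silyloxydienes to γ‑hydroxyenones (Kornblum–DeLaMare‑type collapse) and A(1,3)‑controlled photooxygenation of chiral allylic acetates, and to my knowledge none has been shown on a silyloxyfulvene or used to set a tertiary carbinol by remote acyclic control.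

## Compound list
1 | (Z)‑oct‑2‑en‑1‑ol | CCCCC/C=C\CO | starting material
2 | (Z)‑1‑bromooct‑2‑ene | CCCCC/C=C\CBr | intermediate
3 | 3‑ethoxycyclopent‑2‑en‑1‑one | CCOC1=CC(=O)CC1 | starting material
4 | 2‑chloro‑3‑ethoxycyclopent‑2‑en‑1‑one | CCOC1=C(Cl)C(=O)CC1 | intermediate
5 | rac‑2‑chloro‑3‑ethoxy‑5‑[(Z)‑oct‑2‑enyl]cyclopent‑2‑en‑1‑one | CCCCC/C=C\CC1CC(OCC)=C(Cl)C1=O | intermediate (racemic)
6 | rac‑2‑chloro‑4‑[(Z)‑oct‑2‑enyl]cyclopent‑2‑en‑1‑one | CCCCC/C=C\CC1C=C(Cl)C(=O)C1 | intermediate (racemic)
7 | (4S,5S)‑2,2‑dimethyl‑1,3‑dioxolane‑4,5‑dimethanol | OC[C@@H]1OC(C)(C)O[C@H]1CO | starting material (chiral pool)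
8 | [(4S,5R)‑5‑(iodomethyl)‑2,2‑dimethyl‑1,3‑dioxolan‑4‑yl]methanol | OC[C@@H]1OC(C)(C)O[C@H]1CI | intermediate
9 | methyl acrylate | C=CC(=O)OC | starting material
10 | methyl 4‑[(4S,5S)‑5‑(hydroxymethyl)‑2,2‑dimethyl‑1,3‑dioxolan‑4‑yl]butanoate | OC[C@@H]1OC(C)(C)O[C@H]1CCCC(=O)OC | intermediate
11 | methyl 4‑[(4S,5R)‑5‑formyl‑2,2‑dimethyl‑1,3‑dioxolan‑4‑yl]butanoate | O=C[C@@H]1OC(C)(C)O[C@H]1CCCC(=O)OC | intermediate
12 | aldol adduct (5S,6S fixed; mixture at C7, C8, C12) | CCCCC/C=C\CC1C=C(Cl)C(=O)C1C(O)[C@@H]2OC(C)(C)O[C@H]2CCCC(=O)OC | intermediate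
13 | (7E)‑alkylidene enone acetonide (5S,6S; C12 epimers) | CCCCC/C=C\CC1C=C(Cl)C(=O)/C1=C/[C@@H]2OC(C)(C)O[C@H]2CCCC(=O)OC | intermediate
14 | 12‑deoxypunaglandin 4 (5S,6S,7E,14Z; C12 epimers) | CCCCC/C=C\CC1C=C(Cl)C(=O)/C1=C/[C@H](OC(C)=O)[C@H](CCCC(=O)OC)OC(C)=O | intermediate
15 | 9‑(triethylsilyloxy)fulvene (5S,6S,7E,14Z) | CCCCC/C=C\CC1=CC(Cl)=C(O[Si](CC)(CC)CC)/C1=C/[C@H](OC(C)=O)[C@H](CCCC(=O)OC)OC(C)=O | intermediate
16 | punaglandin 4 (5S,6S,7E,12R,14Z) | CCCCC/C=C\C[C@@]1(O)C=C(Cl)C(=O)/C1=C/[C@H](OC(C)=O)[C@H](CCCC(=O)OC)OC(C)=O | target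

## Summary
Total steps: 12.
Longest linear sequence: 8. All three branches are equal in length: steps 2‑3‑4, 1‑3‑4 or 5‑6‑7, each followed by steps 8–12.

Steps most likely to fail:
1. **Step 12 (new photooxygenation).**
   - Risks: modest facial selectivity, rearrangement of the fulvene endoperoxide if it warms, and a competing ene reaction.
   - Fallback (known chemistry): buy C12 instead of relaying it.
     - Convert (S)‑malic acid to its pivalaldehyde dioxolanone.
     - Alkylate with LiHMDS and 2 (self‑regeneration of the stereocentre; retention corresponds to 12R).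
     - Turn the side‑chain acid into a chloromethyl ketone, reduce the dioxolanone with DIBAL, and close the ring by intramolecular aldol condensation to give (S)‑2‑chloro‑4‑hydroxy‑4‑octenylcyclopentenone.
     - Protect as the silyl ether, then run the established LDA aldol and MsCl/DMAP sequence with 11, swap the acetonide for the diacetate, and desilylate.
2. **Step 11 (silyloxyfulvene formation).**
   - Risks: enolisation at C6–H, ionisation of the acetate, and fulvene dimerisation.
   - Fallback: avoid the fulvene and oxygenate before the union.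
     - Hydroxylate the lithium enolate of 5 with a 2‑sulfonyloxaziridine and protect the alcohol as its TES ether.
     - Carry out DIBAL/H3O⁺ transposition to the racemic 4‑silyloxy enone.
     - Perform the aldol and dehydration with 11. The C12 epimers are now diastereomers because of the tartrate‑derived centres, so they can be separated by chromatography. This costs half of the ring fragment.
3. **Step 3 (α′‑alkylation of the chloro vinylogous ester).**
   - Risks: γ‑deprotonation, O‑alkylation, and decomposition of the enolate.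
   - Fallback: build the ring instead of buying it.
     - Start from (Z)‑dec‑4‑enal, which already holds C11–C20 and the Z‑alkene, and form its tert‑butylimine.
     - Alkylate the metalloenamine (LDA) with 2,3‑dichloropropene and hydrolyse to the 4‑oxopentanal.
     - Cyclise with KOH by intramolecular aldol condensation to 4‑octenylcyclopentenone.
     - Epoxidise with H2O2/NaOH and treat with HCl to give 6.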